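**Retrosynthetic overview**
1. Target acid ⇐ its methyl ester (saponification, last step).
2. The only ring, the 1,2-dioxolane, is formed in the penultimate step by a new catalytic asymmetric (3+2) annulation of a silylperoxycarbenium ion with methyl 3-methylbut-3-enoate. It forms C4–C5 and C3–O and sets C3 and C5.
3. Silyl peroxyketal ⇐ 2-methoxy-1-alkene (cobalt/O2/Et3SiH peroxidation) ⇐ methyl ester (ester methylenation).
4. The 3,5-anti-dimethyl ester ⇐ two cycles of Wittig homologation and Cu-catalysed asymmetric conjugate methylation ⇐ 9-phenylnonanal ⇐ 9-phenylnonan-1-ol.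

Assumption: the sense of induction is taken as written for the ligand or catalyst antipode named in steps 3, 6 and 9 (both antipodes are accessible); the antipode is exchanged if the first analytical run shows the opposite sense.

Catalyst of step 9: "(S,S)-IDPi" is the C2-symmetric imidodiphosphorimidate Brønsted acid built from two (S)-3,3'-bis[3,5-bis(trifluoromethyl)phenyl]-1,1'-bi-2-naphthol units, each phosphorus carrying an N-trifluoromethylsulfonyl imido group. It is the first-screen lead; the 3,3'-aryl wings are the variable to optimise. Compounds 1, 3 and 11 and all reagents are commercial.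

**Step 1**
Reactants: 1 9-phenylnonan-1-ol
Product: 2 9-phenylnonanal
Conditions: TEMPO (10 mol %), PhI(OAc)2 (1.1 equiv), CH2Cl2, rt
Reagents that add atoms: none
Why: TEMPO/PhI(OAc)2 oxidation (oxoammonium catalysis) takes an unhindered primary alcohol to the aldehyde without over-oxidation; no stereocentre is involved.

**Step 2**
Reactants: 2 9-phenylnonanal; 3 methyl (triphenyl-λ5-phosphanylidene)acetate
Product: 4 methyl (2E)-11-phenylundec-2-enoate
Conditions: 3 (1.2 equiv), CH2Cl2, rt, 12 h
Reagents that add atoms: none
Why: Wittig olefination with a stabilised ylide gives the (E)-enoate (>20:1), which is needed for a single facial sense in the next step.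

**Step 3**
Reactants: 4 methyl (2E)-11-phenylundec-2-enoate
Product: 5 methyl (3R)-3-methyl-11-phenylundecanoate
Conditions: MeMgBr (5 equiv), CuI (2 mol %), (R)-Tol-BINAP (3 mol %), t-BuOMe, −20 °C; aq NH4Cl
Reagents that add atoms: methylmagnesium bromide, C[Mg]Br
Why: Cu/Tol-BINAP-catalysed asymmetric conjugate addition of MeMgBr to a linear (E)-enoate is established for β-methyl esters (typically 90–96 % ee); the (R)-ligand is assigned to deliver methyl to the face that gives the 3R centre (the future C4' of the side chain).

**Step 4**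
Reactants: 5 methyl (3R)-3-methyl-11-phenylundecanoate
Product: 6 (3R)-3-methyl-11-phenylundecanal
Conditions: i-Bu2AlH (1.05 equiv), CH2Cl2, −78 °C; aq KNaC4H4O6 (potassium sodium tartrate)
Reagents that add atoms: none
Why: Partial reduction of a methyl ester with one equivalent of i-Bu2AlH at −78 °C stops at the aldehyde oxidation level; the β-stereocentre cannot epimerise.

**Step 5**
Reactants: 6 (3R)-3-methyl-11-phenylundecanal; 3 methyl (triphenyl-λ5-phosphanylidene)acetate
Product: 7 methyl (2E,5R)-5-methyl-13-phenyltridec-2-enoate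
Conditions: 3 (1.2 equiv), CH2Cl2, rt, 12 h
Reagents that add atoms: none
Why: Wittig olefination with the stabilised ylide again gives the (E)-enoate selectively and does not touch the β-methyl centre.

**Step 6**
Reactants: 7 methyl (2E,5R)-5-methyl-13-phenyltridec-2-enoate
Product: 8 methyl (3S,5R)-3,5-dimethyl-13-phenyltridecanoate (3,5-anti)
Conditions: MeMgBr (5 equiv), CuI (2 mol %), (S)-Tol-BINAP (3 mol %), t-BuOMe, −20 °C; aq NH4Cl
Reagents that add atoms: methylmagnesium bromide, C[Mg]Br
Why: Second Cu/Tol-BINAP asymmetric conjugate methylation under catalyst control: the (S)-ligand (antipode of step 3) overrides the remote δ-centre and gives the 3,5-anti (3S,5R) array, and the statistical amplification of two enantioselective steps leaves the major diastereomer essentially enantiopure.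

**Step 7**
Reactants: 8 methyl (3S,5R)-3,5-dimethyl-13-phenyltridecanoate
Product: 9 (4S,6R)-2-methoxy-4,6-dimethyl-14-phenyltetradec-1-ene
Conditions: Cp2TiMe2 (2.5 equiv), PhMe/THF, 65 °C, dark; filtration through basic Al2O3
Reagents that add atoms: dimethyltitanocene (Petasis reagent, Cp2TiMe2), C[Ti](C)(C1C=CC=C1)C1C=CC=C1
Why: Petasis methylenation converts the ester carbonyl into the 2-methoxy-1-alkene regiospecifically (a ketone route would give enol ether regioisomers) under non-basic conditions that leave both stereocentres untouched.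

**Step 8**
Reactants: 9 (4S,6R)-2-methoxy-4,6-dimethyl-14-phenyltetradec-1-ene
Product: 10 triethyl{[(4S,6R)-2-methoxy-4,6-dimethyl-14-phenyltetradecan-2-yl]peroxy}silane (both C2 epimers)
Conditions: Co(thd)2 [Co(C11H19O2)2, thd = 2,2,6,6-tetramethylheptane-3,5-dionate] (5 mol %), Et3SiH (2 equiv), O2 (1 atm), ClCH2CH2Cl, rt
Reagents that add atoms: dioxygen, O=O; triethylsilane, CC[SiH](CC)CC
Why: Isayama–Mukaiyama hydrosilylperoxidation: cobalt-hydride hydrogen-atom transfer to the terminal CH2 gives the α-methoxy tertiary radical, which traps O2 and is silylated, so the peroxide lands on the ketal carbon (Markovnikov); the new ketal centre forms as both epimers and is erased in step 9.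

**Step 9**
Reactants: 10 triethyl{[(4S,6R)-2-methoxy-4,6-dimethyl-14-phenyltetradecan-2-yl]peroxy}silane; 11 methyl 3-methylbut-3-enoate
Product: 14 methyl 2-[(3R,5R)-5-[(2S,4R)-2,4-dimethyl-12-phenyldodecyl]-3,5-dimethyl-1,2-dioxolan-3-yl]acetate, via silylperoxycarbenium ion 12 (not isolated), via open-chain tertiary carbocation 13 (not isolated)
Conditions: (S,S)-IDPi (5 mol %), 11 (3 equiv), PhMe, −78 °C, 24 h; Et3N quench
Reagents that add atoms: none
Why: Proposed new method: the confined chiral imidodiphosphorimidate acid ionises the methoxy group of 10 to the silylperoxycarbenium ion 12, which stays paired with the chiral anion; the anion pocket distinguishes the methyl flank from the branched alkyl flank of the C=O+ unit (as such anions do for silylated methyl alkyl ketones), so the terminal CH2 of 11 adds to one face and sets C5 (R); the tertiary cation 13 is then captured inside the same ion pair by the silylperoxy oxygen through the envelope that keeps both long arms (CH2CO2Me and the side chain) out of the pocket, which closes the ring with the two methyls cis and sets C3 (R); the Et3Si+ released ionises the next molecule of 10 and leaves as Et3SiOMe (silylium relay, so the acid is catalytic); there is no useful substrate bias, so both centres rest on the anion; the closest known reaction types are the SnCl4-promoted, non-enantioselective annulation of silylperoxycarbenium ions with 1,1-disubstituted alkenes and the imidodiphosphorimidate-catalysed asymmetric additions of π-nucleophiles to oxocarbenium ions (Mukaiyama aldol of ketones, Prins cyclisations); an enantioselective C–C bond formation at a peroxycarbenium ion has not been described.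

**Step 10**
Reactants: 14 methyl 2-[(3R,5R)-5-[(2S,4R)-2,4-dimethyl-12-phenyldodecyl]-3,5-dimethyl-1,2-dioxolan-3-yl]acetate
Product: 16 2-[(3R,5R)-5-[(2S,4R)-2,4-dimethyl-12-phenyldodecyl]-3,5-dimethyl-1,2-dioxolan-3-yl]acetic acid, via lithium carboxylate 15 (not isolated)
Conditions: LiOH·H2O (3 equiv), THF/H2O 3:1, 0 °C → rt; 1 M HCl to pH 3, 0 °C
Reagents that add atoms: lithium hydroxide, [Li+].[OH-]
Why: Ester saponification; the dioxolane carbons are fully substituted (no α-hydrogen for Kornblum–DeLaMare cleavage) and tolerate LiOH at 0 °C, no stereocentre is touched, and acidification of the carboxylate gives the target.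

**Compound list**
1 | 9-phenylnonan-1-ol | OCCCCCCCCCc1ccccc1 | starting material
2 | 9-phenylnonanal | O=CCCCCCCCCc1ccccc1 | intermediate
3 | methyl (triphenyl-λ5-phosphanylidene)acetate | COC(=O)C=P(c1ccccc1)(c1ccccc1)c1ccccc1 | starting material
4 | methyl (2E)-11-phenylundec-2-enoate | COC(=O)/C=C/CCCCCCCCc1ccccc1 | intermediate
5 | methyl (3R)-3-methyl-11-phenylundecanoate | C[C@H](CCCCCCCCc1ccccc1)CC(=O)OC | intermediate
6 | (3R)-3-methyl-11-phenylundecanal | C[C@H](CCCCCCCCc1ccccc1)CC=O | intermediate
7 | methyl (2E,5R)-5-methyl-13-phenyltridec-2-enoate | C[C@H](CCCCCCCCc1ccccc1)C/C=C/C(=O)OC | intermediate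
8 | methyl (3S,5R)-3,5-dimethyl-13-phenyltridecanoate | C[C@H](CCCCCCCCc1ccccc1)C[C@H](C)CC(=O)OC | intermediate
9 | (4S,6R)-2-methoxy-4,6-dimethyl-14-phenyltetradec-1-ene | C[C@H](CCCCCCCCc1ccccc1)C[C@H](C)CC(=C)OC | intermediate
10 | triethyl{[(4S,6R)-2-methoxy-4,6-dimethyl-14-phenyltetradecan-2-yl]peroxy}silane (both C2 epimers) | C[C@H](CCCCCCCCc1ccccc1)C[C@H](C)CC(C)(OC)OO[Si](CC)(CC)CC | intermediate
11 | methyl 3-methylbut-3-enoate | C=C(C)CC(=O)OC | starting material
12 | silylperoxycarbenium ion: [(4S,6R)-4,6-dimethyl-14-phenyltetradecan-2-ylidene](triethylsilylperoxy)oxonium, paired with the chiral IDPi anion | C[C@H](CCCCCCCCc1ccccc1)C[C@H](C)CC(C)=[O+]O[Si](CC)(CC)CC | intermediate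
13 | open-chain tertiary carbocation: C3 cation of methyl (5R,7S,9R)-3,5,7,9-tetramethyl-17-phenyl-5-(triethylsilylperoxy)heptadecanoate, paired with the chiral IDPi anion | C[C@H](CCCCCCCCc1ccccc1)C[C@H](C)C[C@@](C)(OO[Si](CC)(CC)CC)C[C+](C)CC(=O)OC | intermediate
14 | methyl 2-[(3R,5R)-5-[(2S,4R)-2,4-dimethyl-12-phenyldodecyl]-3,5-dimethyl-1,2-dioxolan-3-yl]acetate | C[C@H](CCCCCCCCc1ccccc1)C[C@H](C)C[C@]1(C)C[C@](C)(CC(=O)OC)OO1 | intermediate
15 | lithium 2-[(3R,5R)-5-[(2S,4R)-2,4-dimethyl-12-phenyldodecyl]-3,5-dimethyl-1,2-dioxolan-3-yl]acetate | C[C@H](CCCCCCCCc1ccccc1)C[C@H](C)C[C@]1(C)C[C@](C)(CC(=O)[O-])OO1.[Li+] | intermediate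
16 | 2-[(3R,5R)-5-[(2S,4R)-2,4-dimethyl-12-phenyldodecyl]-3,5-dimethyl-1,2-dioxolan-3-yl]acetic acid | C[C@H](CCCCCCCCc1ccccc1)C[C@H](C)C[C@]1(C)C[C@](C)(CC(=O)O)OO1 | target

**Totals**
Total step count: 10. Longest linear sequence: 10 steps (1 → 16); 3 and 11 are purchased.

**Three steps most likely to fail**

Step 9 (the proposed new annulation). Risks: insufficient facial control at C5 or at the ring closure (C3); ionisation of the silylperoxy group in place of the methoxy group; proton loss or fragmentation of the cations. Fallback with known chemistry, setting out from 10 (with 11) and coming back at 14: catalyst control is given up and replaced by separation. 10 and 11 (3 equiv) are treated with SnCl4 (1.0 equiv) in CH2Cl2 at −78 °C, the established stoichiometric annulation of silylperoxycarbenium ions with 1,1-disubstituted alkenes. This gives 14 together with its three ring diastereomers: the (3S,5S)-diastereomer of 14 F1, the (3S,5R)-diastereomer of 14 F2 and the (3R,5S)-diastereomer of 14 F3. Because the side chain is enantiopure all four are diastereomers. The trans pair (F2, F3) is removed on silica, and the two cis esters (14 and F1) are separated by preparative HPLC. 14 is identified by NOE between the ring methyls and by comparison of a hydrolysed sample with the data of the natural acid. Pure 14 rejoins the route at step 10.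

Step 8 (cobalt-catalysed silylperoxidation of an acid-labile enol ether). Risks: hydrolysis of 9, reduction of the peroxide by excess silane, loss of 10 on silica. Fallback, setting out from 9 and coming back at 10: an ionic perhydration replaces the radical peroxidation. Acid-catalysed Markovnikov addition of anhydrous ethereal H2O2 (5 equiv, pyridinium p-toluenesulfonate 2 mol %, Et2O, 0 °C; the reaction by which 2-methoxypropene caps hydroperoxides) gives (4S,6R)-2-hydroperoxy-2-methoxy-4,6-dimethyl-14-phenyltetradecane F4. O-Silylation (Et3SiCl, imidazole, DMF, 0 °C) then gives 10.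

Step 6 (catalyst-controlled anti methylation). Risks: MeMgBr is the least reactive Grignard reagent in this chemistry, and a few per cent of the 3,5-syn diastereomer would be inseparable from oily 8. Fallback, setting out from 7 and coming back at 8: auxiliary control replaces catalyst control.
- 7 is saponified (LiOH, THF/H2O; acid work-up) to (2E,5R)-5-methyl-13-phenyltridec-2-enoic acid F5.
- F5 is activated as (2E,5R)-5-methyl-13-phenyltridec-2-enoic pivalic anhydride F6 (t-BuCOCl, Et3N, THF, −20 °C; used in the same flask).
- F6 acylates (4R)-4-phenyl-1,3-oxazolidin-2-one (LiCl, rt) to give (4R)-3-[(2E,5R)-5-methyl-13-phenyltridec-2-enoyl]-4-phenyl-1,3-oxazolidin-2-one F7.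
- Conjugate addition of MeMgBr/CuBr·SMe2 (THF/Me2S, −40 → −20 °C) to the chelated s-cis imide occurs anti to the phenyl group and gives (4R)-3-[(3S,5R)-3,5-dimethyl-13-phenyltridecanoyl]-4-phenyl-1,3-oxazolidin-2-one F8. Its minor diastereomer can be removed by chromatography or crystallisation.
- NaOMe in MeOH (0 °C) releases 8 and the auxiliary.

**Further compounds**
F1 | step 9 | methyl 2-[(3S,5S)-5-[(2S,4R)-2,4-dimethyl-12-phenyldodecyl]-3,5-dimethyl-1,2-dioxolan-3-yl]acetate | C[C@H](CCCCCCCCc1ccccc1)C[C@H](C)C[C@@]1(C)C[C@@](C)(CC(=O)OC)OO1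
F2 | step 9 | methyl 2-[(3S,5R)-5-[(2S,4R)-2,4-dimethyl-12-phenyldodecyl]-3,5-dimethyl-1,2-dioxolan-3-yl]acetate | C[C@H](CCCCCCCCc1ccccc1)C[C@H](C)C[C@]1(C)C[C@@](C)(CC(=O)OC)OO1
F3 | step 9 | methyl 2-[(3R,5S)-5-[(2S,4R)-2,4-dimethyl-12-phenyldodecyl]-3,5-dimethyl-1,2-dioxolan-3-yl]acetate | C[C@H](CCCCCCCCc1ccccc1)C[C@H](C)C[C@@]1(C)C[C@](C)(CC(=O)OC)OO1
F4 | step 8 | (4S,6R)-2-hydroperoxy-2-methoxy-4,6-dimethyl-14-phenyltetradecane (both C2 epimers) | C[C@H](CCCCCCCCc1ccccc1)C[C@H](C)CC(C)(OC)OO
F5 | step 6 | (2E,5R)-5-methyl-13-phenyltridec-2-enoic acid | C[C@H](CCCCCCCCc1ccccc1)C/C=C/C(=O)O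
F6 | step 6 | (2E,5R)-5-methyl-13-phenyltridec-2-enoic pivalic anhydride | C[C@H](CCCCCCCCc1ccccc1)C/C=C/C(=O)OC(=O)C(C)(C)C
F7 | step 6 | (4R)-3-[(2E,5R)-5-methyl-13-phenyltridec-2-enoyl]-4-phenyl-1,3-oxazolidin-2-one | C[C@H](CCCCCCCCc1ccccc1)C/C=C/C(=O)N1C(=O)OC[C@H]1c1ccccc1
F8 | step 6 | (4R)-3-[(3S,5R)-3,5-dimethyl-13-phenyltridecanoyl]-4-phenyl-1,3-oxazolidin-2-one | C[C@H](CCCCCCCCc1ccccc1)C[C@H](C)CC(=O)N1C(=O)OC[C@H]1c1ccccc1
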